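Tuesday's flask holds less G than X, so G is its limiting reagent, while Wednesday's holds more, so there X is.

all flasks: X 0.10 M

| charge | G | remark | time |
|---|---|---|---|
| south | 0.13 M | run made earlier |  |
| south-east | 0.30 M | run made earlier |  |
| Tuesday's | 0.0950 M |  | 15 h |
| Wednesday's | 0.190 M |  | 15 h |

| run | time / h | E / % | X / % | D / % | J / % |
|---|---|---|---|---|---|
| south | 1.33 | 0.1 | 91.2 | 8.4 | 0 |
| south | 2.50 | 0.8 | 84.8 | 14.2 | 0.6 |
| south | 4.00 | 2.0 | 77.7 | 20.7 | 0 |
| south | 5.00 | 2.6 | 73.1 | 23.9 | 0.2 |
| south | 6.00 | 4.0 | 69.1 | 26.3 | 0.1 |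
| south | 8.00 | 5.3 | 62.4 | 31.2 | 0.7 |
| south-east | 1.33 | 0.3 | 81.2 | 18.0 | 0.3 |
| south-east | 2.50 | 2.1 | 68.2 | 29.5 | 0.2 |
| south-east | 4.00 | 3.6 | 55.4 | 40.3 | 0.3 |
| south-east | 5.00 | 5.1 | 48.0 | 45.6 | 0.7 |
| south-east | 6.00 | 6.5 | 42.0 | 49.2 | 1.0 |
| south-east | 8.00 | 10.7 | 33.3 | 54.6 | 1.4 |

(each reading ± 0.3 percentage points)

- reactions considered so far: G + L -> J + Q; X + G -> D + Q; G + D -> L + Q; D -> E; G + J <-> Z + Q

- which of these there is most of at the end, counted by the X in it, Tuesday's (X / J / D / E)
- which of these there is most of at the end, counted by the X in it, Wednesday's (X / J / D / E)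
- the largest of these amounts at the end, in percent of the X charged, Tuesday's
- the largest of these amounts at the end, in percent of the X charged, Wednesday's

The ledger follows each G, and this reckoning is my own.

1. Each X that reacts takes one G and gives one D, and D → E takes no G. The south-east run's last line sums to 100% with J at 1.4%, so the later adducts are a small entry.

2. With rate k c(X) c(G), that last line gives k = 0.530 /M/h.

3. Any species above half of the X charged is the largest, since the others share the remainder. The crossing time, at which X reaches that mark, is 20.4 h for Tuesday's flask. By then the crossing has cost 0.0500 M of G.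

4. Tuesday's crossing comes later than 15 h, so X stays largest, at 57.5%. The books show 0.0425 M of G spent.

5. Wednesday's crossing comes at 8.13 h, earlier than 15 h, and X ends at 31.2%. In Wednesday's flask, X keeps the lead over D at 15 h only if E with the later adducts holds over 37.6%. The pace of E between the south-east run's last two readings, carried on from its last reading to 15 h, gives about 25.4%, less than that mark. This is an estimate from a run with more G than Wednesday's flask, and by it D leads.

The forecast names X at 57% (54% to 60%) for Tuesday's flask, with the words “X is therefore largest”. For Wednesday's flask it names D at 48% (44% to 52%).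

The simulation gives X at 57.1% for Tuesday's flask and D at 47.5% for Wednesday's, so the forecast stands.

    G + L → J + Q (k = 0.0489 /M/min)
    X + G → D + Q (k = 0.00902 /M/min)
    G + D → L + Q (k = 4.29 × 10⁻⁴ /M/min)
    D → E (k = 6.26 × 10⁻⁴ /min)
    G + J ⇌ Z + Q (K = 3.12, k = 0.00355 /M/min)

In Tuesday's flask, whose crossing was reckoned at 20.4 h, X + G ran beside D → E with X at 72.4% after 7.50 h, and at 15.0 h D was still made 1.33 times faster than used up. In Wednesday's flask, reckoned to cross at 8.13 h, X stood at 51.9% after 7.50 h, and both steps ran on until E held 19.8% at 15.0 h.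

Tuesday's flask with 0.38 M of G crosses, by the same reckoning, at 3.72 h, earlier than 15 h, and leaves 8.18% of X. The simulation gives X at 8.14% and D as the largest, at 57.4%.

The data were computed for substances that don't exist, and the scatter is random.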